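**Plan**

1. The target is a C19 gibberellin with a five-membered ring B, a 19,10-lactone, a 3β-hydroxyl, a C7 acid on C6 and a 16-hydroxy-16-methyl group (gibberellane numbering throughout). The retrosynthesis first returns C3–OH to a C3 ketone and C16(OH)CH3 to the 17-nor-16-ketone, that is to a C16=C17 methylene compound.
2. Ring B is a cyclopentane made of C5, C6, C8, C9 and C10, and the carboxyl carbon C7 hangs on C6 directly beside the fully substituted bridgehead C8. This is what remains when a cyclohexanone pushes its carbonyl carbon out of the ring, so cutting C6–C8 and rejoining C7 to C8 gives a ring B-homo 6-diazo-7-ketone (photochemical Wolff contraction in the forward sense).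
3. That ketone is cut at C3–C4 (reductive aldol), C4–C5 (Rauhut–Currier), O10–C19 and C1–C10 (acylation, organocerium addition), C13–C16 (vinyl radical closure) and C8–C14/C9–C11 (Diels–Alder). This leads back to 2-(2-bromoallyl)-5-methoxy-1,4-benzoquinone and butadiene.
4. Forward order: ring B as a quinone, ring C, ring D, the lactone, ring A, contraction of ring B, then C16 and C3.
5. Stereochemistry: C8 and C9 come from the catalysed suprafacial cycloaddition; C13, C10, C5 and C4 are relayed from them by ring geometry, convex-face attack and tethering; C6 by ester equilibration; C16 by exo attack of MeMgBr; C3 by equatorial hydride delivery.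

Key step: step 12

**Remarks on the chemistry**

- Numbering and faces: every intermediate carries gibberellane numbers (ring B: C5–C10, with C7 in the ring until step 12; ring C: C8, C9, C11–C14; ring D: C8, C13–C16, C17 on C16). β is the face of ring B that bears H-5, H-9 and C15; α is the face that bears O-10, C11 and C14.
- Assumption: the (R)-configured oxazaborolidine–AlBr3 catalyst is taken to expose the quinone face that leads to 7 as drawn; if the sense of induction on this quinone is the opposite one, the mirror-image catalyst is used.
- Compounds 17 to 25 are written as the 3α-alcohols expected from step 10; any 3β-epimer carried along converges on ketone 26.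

**Route**

Step 1
Reactants: 1 1-bromo-2,4,5-trimethoxybenzene; 2 2,3-dibromoprop-1-ene
Product: 4 1-(2-bromoprop-2-en-1-yl)-2,4,5-trimethoxybenzene, via aryl Grignard reagent 3 (not isolated)
Conditions: Mg, THF, 50 °C; then 2, CuI (5 mol %), THF, −20 → 20 °C
Reagents that add atoms: 2,3-dibromoprop-1-ene 2, C=C(Br)CBr
Why: Copper-catalysed allylic substitution of the aryl Grignard reagent on the allylic C–Br bond (SN2 and SN2′ paths give the same 2-bromoallyl arene), the vinylic bromide being inert.

Step 2
Reactants: 4 1-(2-bromoprop-2-en-1-yl)-2,4,5-trimethoxybenzene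
Product: 5 2-(2-bromoprop-2-en-1-yl)-5-methoxycyclohexa-2,5-diene-1,4-dione
Conditions: (NH4)2Ce(NO3)6, MeCN/H2O, 0 °C
Reagents that add atoms: water, O
Why: Oxidative demethylation of the para-dimethoxy pair by tetravalent cerium, the usual way from 1,2,4-trimethoxyarenes to 2-methoxy-1,4-benzoquinones, with water supplying both carbonyl oxygens.

Step 3
Reactants: 5 2-(2-bromoprop-2-en-1-yl)-5-methoxycyclohexa-2,5-diene-1,4-dione; 6 buta-1,3-diene
Product: 7 cis-fused adduct, 4a-(2-bromoprop-2-en-1-yl)-2-methoxy-4a,5,8,8a-tetrahydronaphthalene-1,4-dione (naphthalene C1 = C10, C4 = C7, C4a = C8, C8a = C9; bromoallyl group cis to H-9)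
Conditions: 6 (excess), (R)-3,3-diphenyl-1-(2-methylphenyl)tetrahydro-1H,3H-pyrrolo[1,2-c][1,3,2]oxazaborole (10 mol %), AlBr3 (8 mol %), CH2Cl2, −78 → −40 °C
Reagents that add atoms: buta-1,3-diene 6, C=CC=C
Why: Catalytic enantioselective Diels–Alder reaction of a quinone, in which the methoxy-bearing double bond is a deactivated vinylogous ester so that butadiene adds to C8=C9, suprafacial addition gives the cis ring fusion, and the chiral Lewis acid selects the quinone face and so fixes C8 and C9.

Step 4
Reactants: 7 cis-fused Diels–Alder adduct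
Product: 8 2,3-dihydro derivative of 7, 4a-(2-bromoprop-2-en-1-yl)-2-methoxy-2,3,4a,5,8,8a-hexahydronaphthalene-1,4-dione (cis fusion kept; the methoxy-bearing C5 as an epimer mixture)
Conditions: Zn dust, AcOH, 20 °C
Reagents that add atoms: none
Why: Dissolving-metal reduction of the ene-1,4-dione saturates C5–C6 only, the isolated alkene and the vinyl bromide being inert, and the weakly acidic medium leaves the enolisable H-9 and hence the cis fusion in place.

Step 5
Reactants: 8 saturated 1,4-dione
Product: 9 rings B, C and D tricyclic diketone (ketones at C7 and C10; 5-methoxy, epimers; ring D closed by the C13–C16 bond; exocyclic C16=C17)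
Conditions: Bu3SnH, 2,2'-azobis(2-methylpropanenitrile) (cat.), benzene, 80 °C, stannane kept at about 0.05 M
Reagents that add atoms: none
Why: 5-exo-trig vinyl radical cyclisation by the tin hydride method, in which the bromoallyl chain is axial on ring C so the C16 radical can reach C13 only from that face, closing the bicyclo[3.2.1]octane and setting C13, while the stannane concentration traps the C12 radical before homoallyl rearrangement.

Step 6
Reactants: 9 tricyclic diketone; 10 2-(2-bromoethyl)-1,3-dioxolane; 11 prop-2-enoyl chloride
Product: 13 tertiary acrylate of the C10 carbinol (10α-acryloyloxy; 2-(1,3-dioxolan-2-yl)ethyl chain on the β face; C7 ketone; 5-methoxy), via cerium alkoxide 12 (not isolated)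
Conditions: 10, Mg, THF, 25 °C; CeCl3, THF, −78 °C; then 9, −78 °C; then 11, −78 → 0 °C
Reagents that add atoms: [2-(1,3-dioxolan-2-yl)ethyl]magnesium bromide (from 10), Br[Mg]CCC1OCCO1; prop-2-enoyl chloride 11, C=CC(Cl)=O
Why: Organocerium 1,2-addition followed by acylation of the alkoxide in the same flask, where C10 is activated by its α-methoxy group while C7 is neopentylic, and the reagent enters from the convex β face opposite C11 and C14 so that O-10 ends on the α face as the lactone requires.

Step 7
Reactants: 13 tertiary acrylate
Product: 14 enone acrylate (C5=C6–C7=O enone; 10α-acryloyloxy)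
Conditions: 1,8-diazabicyclo[5.4.0]undec-7-ene (DBU), CH2Cl2, 0 → 20 °C
Reagents that add atoms: none
Why: E1cB β-elimination of methanol from the β-methoxy ketone gives the C5=C6 enone conjugated with C7.

Step 8
Reactants: 14 enone acrylate
Product: 15 α-methylene-γ-lactone (19,10-lactone cis-fused to ring B with O-10 and C4 on the α face and H-5 on the β face; C4=C18 methylene; C7 ketone; dioxolane acetal)
Conditions: PMe3 (30 mol %), t-BuOH/THF, 20 °C
Reagents that add atoms: none
Why: Intramolecular Rauhut–Currier reaction (phosphine-catalysed Michael cycloisomerisation), in which PMe3 adds to the acrylate terminus, the ester enolate closes 5-exo-trig onto C5 from the face of O-10 to which it is tied, which sets C5, and loss of the phosphine leaves the exocyclic methylene C18.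

Step 9
Reactants: 15 α-methylene lactone acetal
Product: 16 aldehyde (as 15, with the acetal opened to the C3 aldehyde on the C1–C2 chain)
Conditions: 2 M HCl, THF, 20 °C
Reagents that add atoms: water, O
Why: Acid-catalysed acetal hydrolysis frees the C3 aldehyde, dilute acid at room temperature leaving both exocyclic alkenes in place.

Step 10
Reactants: 16 aldehyde
Product: 17 ring B-homo lactone ketone, 3α-hydroxy-7-oxo-20-norkaur-16-en-19,10-olide skeleton (3α-OH equatorial; 4β-methyl C18; lactone on the α face; H-5β; H-9β; C15–C16 bridge β)
Conditions: [(Ph3P)CuH]6 (0.25 equiv), toluene, −40 → 0 °C; then 1 M HCl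
Reagents that add atoms: none
Why: Copper hydride reductive aldol cyclisation, in which hydride from monovalent copper adds to the unhindered C18 methylene and so forms the C4 lactone enolate without base (C6 and C2 stay un-enolised), the enolate adds 6-exo-trig to the C3 aldehyde on the only face the C1–C2 tether can reach, which fixes C4, and the metal-bridged chair should place the 3-OH equatorial, a centre corrected in steps 16 and 17.

Step 11
Reactants: 17 ring B-homo lactone ketone
Product: 19 ring B-homo 6-diazo-7-ketone (3α-hydroxy; 16-methylene; 19,10-lactone), via bis(trifluoroacetyl) derivative 18 (not isolated)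
Conditions: LiN(SiMe3)2 (2.3 equiv), THF, −78 °C; CF3CO2CH2CF3; then 4-acetamidobenzenesulfonyl azide, Et3N, H2O, MeCN, 20 °C
Reagents that add atoms: 4-acetamidobenzenesulfonyl azide, CC(=O)Nc1ccc(cc1)S(=O)(=O)N=[N+]=[N-]
Why: Detrifluoroacetylative diazo transfer (a Regitz-type reaction), which can occur only at C6 because C8 is quaternary and the lactone has no α-hydrogen, the trifluoroacetate formed at O-3 being cleaved by the aqueous amine.

Step 12
Reactants: 19 ring B-homo 6-diazo-7-ketone
Product: 22 methyl ester of the ring-contracted acid (C7 methyl ester on the β face of C6; H-6α; 3α-OH; 16-methylene; 19,10-lactone), via ketene 20 (not isolated), via ester epimer mixture 21 (not isolated)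
Conditions: hν (350 nm), MeOH, 20 °C; then NaOMe, MeOH, 50 °C
Reagents that add atoms: methanol, CO
Why: Excitation of the diazo ketone, held s-cis by the ring, expels N2 with a concerted 1,2-shift of C8 from C7 to C6 (photochemical Wolff rearrangement; closest known type: ring contraction of 2-diazocycloalkanones to cycloalkanecarboxylic esters), so ketene 20 forms without a free carbene. The shift itself closes ring B as the cyclopentane C5–C6–C8–C9–C10 (closure by 1,2-alkyl shift, six-membered to five-membered, new bond C6–C8) and makes C7 the exocyclic ketene carbon, which methanol captures. C8 migrates with retention, so the bridgehead and every other centre stay as they are. C6, the one new stereocentre, is first formed unselectively by protonation of the ketene hemiacetal (21) and is then set by NaOMe equilibration through the ester enolate, the framework favouring the ester on the β face, trans to C4 and cis to H-5. The step needs regiocontrol of migration and preference for rearrangement over O–H insertion: C8 is the only group that can migrate, the diazo group can sit only on C6, and the enforced s-cis geometry favours the concerted shift.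

Step 13
Reactants: 22 methyl ester of the ring-contracted acid
Product: 23 ring-contracted 16-methylene acid (free C7 acid on the β face of C6; 3α-OH; 19,10-lactone)
Conditions: LiSPr, HMPA, 20 °C; then 1 M HCl
Reagents that add atoms: none
Why: SN2 demethylation of the hindered ester by thiolate, a standard method for gibberellin methyl esters that touches neither the lactone nor C6.

Step 14
Reactants: 23 ring-contracted 16-methylene acid
Product: 24 17-nor-16-ketone of 23
Conditions: O3, CH2Cl2/MeOH, −78 °C; then Me2S
Reagents that add atoms: ozone, [O-][O+]=O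
Why: Ozonolysis of the only alkene, with reductive work-up, gives the bicyclo[3.2.1]octanone.

Step 15
Reactants: 24 17-nor-16-ketone
Product: 25 3-epimer of the target (3α-OH; 16-hydroxy-16-methyl with the hydroxyl endo, on the side of C11 and C12)
Conditions: MeMgBr (5 equiv), THF, −78 → 0 °C; then 1 M HCl
Reagents that add atoms: methylmagnesium bromide, C[Mg]Br
Why: Grignard addition to the bicyclo[3.2.1]octan-6-one from the exo face, away from the C9–C11–C12 bridge, puts the methyl group exo and the hydroxyl endo as in the target, the carboxylate and alkoxide formed first being inert and the neopentylic lactone carbonyl not being attacked at low temperature.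

Step 16
Reactants: 25 3-epimer of the target
Product: 26 3-oxo acid (C3 ketone; 16-hydroxy-16-methyl; C7 acid; 19,10-lactone)
Conditions: 1,1,1-triacetoxy-1,1-dihydro-1,2-benziodoxol-3(1H)-one, CH2Cl2, 20 °C
Reagents that add atoms: none
Why: Dess–Martin oxidation of the secondary 3-OH, the tertiary 16-OH and the acid being inert and the non-basic medium avoiding retro-Claisen opening of the β-keto lactone.

Step 17
Reactants: 26 3-oxo acid
Product: 27 target (3β-OH axial)
Conditions: K[(s-Bu)3BH] (4 equiv), THF, −78 °C; then 1 M HCl at −78 °C
Reagents that add atoms: none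
Why: Reduction with a bulky trialkylborohydride, which attacks the C3 ketone along the equatorial path and gives the axial 3β-alcohol, the cold quench preventing retro-aldol epimerisation; C7 is now a carboxylate, so no second ketone competes.

**Compound list**

1 | 1-bromo-2,4,5-trimethoxybenzene | COc1cc(OC)c(OC)cc1Br | starting material
2 | 2,3-dibromoprop-1-ene | C=C(Br)CBr | starting material
3 | (2,4,5-trimethoxyphenyl)magnesium bromide (not isolated) | COc1cc(OC)c(OC)cc1[Mg]Br | intermediate
4 | 1-(2-bromoprop-2-en-1-yl)-2,4,5-trimethoxybenzene | COc1cc(OC)c(OC)cc1CC(Br)=C | intermediate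
5 | 2-(2-bromoprop-2-en-1-yl)-5-methoxycyclohexa-2,5-diene-1,4-dione | COC1=CC(=O)C(CC(Br)=C)=CC1=O | intermediate
6 | buta-1,3-diene | C=CC=C | starting material
7 | cis-4a-(2-bromoprop-2-en-1-yl)-2-methoxy-4a,5,8,8a-tetrahydronaphthalene-1,4-dione (bromoallyl on C8 cis to H-9) | COC1=CC(=O)[C@@]2(CC(Br)=C)CC=CC[C@H]2C1=O | intermediate
8 | cis-4a-(2-bromoprop-2-en-1-yl)-2-methoxy-2,3,4a,5,8,8a-hexahydronaphthalene-1,4-dione (C5 epimers) | COC1CC(=O)[C@@]2(CC(Br)=C)CC=CC[C@H]2C1=O | intermediate
9 | rings B, C and D diketone: C7 and C10 ketones, 5-methoxy (epimers), ring D closed, exocyclic C16=C17 | COC1C(=O)[C@@H]2CC[C@@H]3C[C@]2(CC3=C)C(=O)C1 | intermediate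
10 | 2-(2-bromoethyl)-1,3-dioxolane | BrCCC1OCCO1 | starting material
11 | prop-2-enoyl chloride | C=CC(Cl)=O | starting material
12 | dichlorocerium 10α-alkoxide carrying the 2-(1,3-dioxolan-2-yl)ethyl chain on the β face of C10 (not isolated) | Cl[Ce](Cl)O[C@]1(CCC2OCCO2)[C@@H]2CC[C@@H]3C[C@]2(CC3=C)C(=O)CC1OC | intermediate
13 | 10α-acryloyloxy ketone: tertiary acrylate at C10, C7 ketone, 5-methoxy (epimers) | C=CC(=O)O[C@]1(CCC2OCCO2)[C@@H]2CC[C@@H]3C[C@]2(CC3=C)C(=O)CC1OC | intermediate
14 | enone acrylate: C5=C6–C7=O, 10α-acryloyloxy | C=CC(=O)O[C@]1(CCC2OCCO2)[C@@H]2CC[C@@H]3C[C@]2(CC3=C)C(=O)C=C1 | intermediate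
15 | α-methylene-γ-lactone: 19,10-lactone cis-fused to ring B, H-5β, C4=C18, C7 ketone, dioxolane acetal | C=C1C(=O)O[C@]2(CCC3OCCO3)[C@@H]3CC[C@@H]4C[C@]3(CC4=C)C(=O)C[C@@H]21 | intermediate
16 | aldehyde: as 15 with a 3-oxopropyl chain on C10 | C=C1C(=O)O[C@]2(CCC=O)[C@@H]3CC[C@@H]4C[C@]3(CC4=C)C(=O)C[C@@H]21 | intermediate
17 | ring B-homo lactone ketone: 3α-hydroxy-7-oxo-20-norkaur-16-en-19,10-olide skeleton | C[C@@]12C(=O)O[C@]3(CC[C@H]1O)[C@@H]1CC[C@@H]4C[C@]1(CC4=C)C(=O)C[C@@H]32 | intermediate
18 | 6-trifluoroacetyl derivative of 17 with a 3-O-trifluoroacetate (not isolated) | C[C@@]12C(=O)O[C@]3(CC[C@H]1OC(=O)C(F)(F)F)[C@@H]1CC[C@@H]4C[C@]1(CC4=C)C(=O)C(C(=O)C(F)(F)F)[C@@H]32 | intermediate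
19 | ring B-homo 6-diazo-7-ketone (3α-OH, 16-methylene, 19,10-lactone) | C[C@@]12C(=O)O[C@]3(CC[C@H]1O)[C@@H]1CC[C@@H]4C[C@]1(CC4=C)C(=O)C(=[N+]=[N-])[C@@H]32 | intermediate
20 | ring-contracted ketene, C6=C7=O exocyclic to the five-membered ring B (not isolated) | C[C@@]12C(=O)O[C@]3(CC[C@H]1O)[C@@H]1CC[C@@H]4C[C@]1(CC4=C)C(=C=O)[C@@H]32 | intermediate
21 | ring-contracted methyl ester as a C6 epimer mixture (not isolated) | C[C@@]12C(=O)O[C@]3(CC[C@H]1O)[C@@H]1CC[C@@H]4C[C@]1(CC4=C)C(C(=O)OC)[C@@H]32 | intermediate
22 | methyl ester of the ring-contracted acid (CO2Me β on C6, H-6α; 3α-OH; 16-methylene; 19,10-lactone) | C[C@@]12C(=O)O[C@]3(CC[C@H]1O)[C@@H]1CC[C@@H]4C[C@]1(CC4=C)[C@@H](C(=O)OC)[C@@H]32 | intermediate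
23 | ring-contracted 16-methylene acid (C7 acid β on C6; 3α-OH; 19,10-lactone) | C[C@@]12C(=O)O[C@]3(CC[C@H]1O)[C@@H]1CC[C@@H]4C[C@]1(CC4=C)[C@@H](C(=O)O)[C@@H]32 | intermediate
24 | 17-nor-16-oxo derivative of 23 | C[C@@]12C(=O)O[C@]3(CC[C@H]1O)[C@@H]1CC[C@@H]4C[C@]1(CC4=O)[C@@H](C(=O)O)[C@@H]32 | intermediate
25 | 3-epimer of the target (3α-OH, 16-hydroxy-16-methyl) | C[C@@]12C(=O)O[C@]3(CC[C@H]1O)[C@@H]1CC[C@@H]4C[C@]1(C[C@]4(C)O)[C@@H](C(=O)O)[C@@H]32 | intermediate
26 | 3-oxo acid | C[C@@]12C(=O)O[C@]3(CCC1=O)[C@@H]1CC[C@@H]4C[C@]1(C[C@]4(C)O)[C@@H](C(=O)O)[C@@H]32 | intermediate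
27 | CNP0343121.3 (3β,16-dihydroxy-16-methyl acid lactone) | C[C@@]12C(=O)O[C@]3(CC[C@@H]1O)[C@@H]1CC[C@@H]4C[C@]1(C[C@]4(C)O)[C@@H](C(=O)O)[C@@H]32 | target

**Step count and risks**

Total step count: 17. Longest linear sequence: 17 steps, from compound 1 to compound 27; the route is fully linear.

The three steps most likely to fail:

First risk, step 3: what may go wrong is weak facial discrimination by the catalyst, or a cycloaddition that is too slow at low temperature because the reacting double bond is trisubstituted and butadiene is unactivated. Fallback: setting out from 5, the cycloaddition is run thermally without catalyst (benzene, sealed vessel, 100 °C), which should give 7 together with its mirror image, the enantiomeric Diels–Alder adduct F1. The two are separated by preparative chromatography on a chiral stationary phase (cellulose tris(3,5-dimethylphenylcarbamate)), and the route is rejoined at 7.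

Second risk, step 6: what may go wrong is loss of site selectivity (attack or proton abstraction at the C7 carbonyl group), poor facial selectivity at C10, and incomplete acylation of the hindered alkoxide. Fallback: setting out from 9, C7 is first masked by kinetic enolisation toward C6 with internal silyl trapping (LiN(SiMe3)2, Me3SiCl, THF, −78 °C), giving the C7 trimethylsilyl enol ether F2. The same organocerium addition and acryloyl chloride quench, now on the only remaining ketone, give the 10α-acryloyloxy silyl enol ether F3. Buffered fluoride (Bu4NF, AcOH, THF, 0 °C) then frees the C7 ketone, and the route is rejoined at 13.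

Third risk, step 10: what may go wrong is conjugate reduction that is not followed by ring closure (protonation of the enolate), or competing 1,2-reduction of the aldehyde. Fallback: setting out from 16, a selenolate-triggered Michael–aldol sequence (Me2AlSePh, made from Me3Al and PhSeH, CH2Cl2, −78 °C) adds selenium to C18 and closes ring A through the aluminium enolate, giving the 18-(phenylselanyl) aldol F4. Radical deselenation (Bu3SnH, 2,2'-azobis(2-methylpropanenitrile), benzene, 80 °C) turns CH2SePh into the C18 methyl group, and the route is rejoined at 17.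

Further compounds

F1 | step 3 | enantiomeric Diels–Alder adduct (mirror image of 7) | COC1=CC(=O)[C@]2(CC(Br)=C)CC=CC[C@@H]2C1=O
F2 | step 6 | C7 trimethylsilyl enol ether of 9 (C6=C7, C10 ketone free) | COC1C(=O)[C@@H]2CC[C@@H]3C[C@]2(CC3=C)C(O[Si](C)(C)C)=C1
F3 | step 6 | 10α-acryloyloxy C7 trimethylsilyl enol ether | C=CC(=O)O[C@]1(CCC2OCCO2)[C@@H]2CC[C@@H]3C[C@]2(CC3=C)C(O[Si](C)(C)C)=CC1OC
F4 | step 10 | 18-(phenylselanyl) derivative of 17 | c1ccccc1[Se]C[C@@]12C(=O)O[C@]3(CC[C@H]1O)[C@@H]1CC[C@@H]4C[C@]1(CC4=C)C(=O)C[C@@H]32
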